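Take the logarithm of the solid substrate first, because it shows quickly how far a simple decay law can carry a short run.

all flasks: solid substrate 0.24 M; free catalyst 20 mol%

| flask | remark | time |
|---|---|---|
| Saturday's | the very flask that is asked about, followed so far |  |
| flask |  | 4.0 min |

Saturday's run (percent of the solid substrate charged)

| time / s | solid substrate / % | catalyst intermediate / % | starting material / % | product / % |
|---|---|---|---|---|
| 10.0 | 93 | 3 | 9 | 2 |
| 20.0 | 86 | 1 | 14 | 1 |
| 30.0 | 80 | 0 | 23 | 0 |
| 50.0 | 66 | 3 | 31 | 0 |
| 80.0 | 55 | 1 | 40 | 7 |
| 90.0 | 48 | 2 | 40 | 4 |

(scatter of a reading: 2 percentage points)

- the largest share of what was charged as solid substrate, at 4.0 min belongs to (catalyst intermediate / starting material / product)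
- the largest share itself, whichever of these holds it, in percent of the solid substrate charged

- solid, in amounts per volume of the solution: solid substrate
- at the start none of the solid substrate is in solution
- starting material means what is dissolved; the solid is not counted in it

My rule of thumb was pseudo-first-order dissolving. On Saturday the flask lost 0.319 of a decade of solid by 90.0 s, so 4.0 min would bring 0.850 of a decade and leave 14.1 %.

But solid dissolves into room in the solution, so I read its rate against dissolved starting material. Over the first 30.0 s the solid went at 0.00667 s⁻¹ of the charge with 14 % dissolved, and from 50.0 s to 90.0 s at 0.00450 s⁻¹ with 40 % dissolved. A straight line through these gives a slope k of 0.00833 s⁻¹ and meets zero rate at 94.0 % of the charge. That is the ceiling c*, the dissolved concentration at which the solid stops going, 0.226 M, a reading carrying the scatter of 2 percentage points on each number.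

The log rule stops where room outgrows solid: at 90.0 s their ratio was already 1.13. Clearing the remaining 48 % by 4.0 min needed dissolved starting material to average below 55.6 %. At 90.0 s Saturday's flask read 40 % of starting material and 4 % of product, so I expected more starting material than product at 4.0 min.

The forecast named starting material at 52 %, range 43 % to 61 %, and judged that “Starting material most likely still leads”.

The flask gave starting material at 65.3 %.

    starting material + free catalyst ⇌ catalyst intermediate (K = 31.5 M⁻¹, k = 0.0702 M⁻¹ s⁻¹)
    catalyst intermediate ⇌ free catalyst + product (K = 0.196 M, k = 4.12 s⁻¹)
    solid substrate ⇌ starting material, rate k3*(cs3 - [starting material]) while solid is left; crystals form when [starting material] > cs3 (solubility = 0.220 M, k = 0.00858 s⁻¹)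

At 4.00 min the flask held 4.30 % of its charge as solid, less than the logarithmic 14.1 %. Its starting material came to 0.157 M, below c* of 0.226 M. The neighbour flask charged with 0.096 M stood below c* even if fully dissolved, and at 4.00 min it held 0 % of solid.

The runs are simulated for an exercise, noise included.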